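(The numbers in the tables were generated by integration on assumed constants, and the scatter is random.)

A small charge of initiator is what I followed through these flasks.

| flask | free monomer | transfer agent | initiator | remark | time |
|---|---|---|---|---|---|
| north | 0.99 M | 0.297 M | 1.8 mM | run made earlier |  |
| south-east | 0.99 M | 0.297 M | 14 mM | run made earlier |  |
| south-west | 0.99 M | 0.297 M | 130 mM | run made earlier |  |
| alder | 0.99 M | 0.297 M | 1.5 mM |  | 40 h |
| oak | 0.99 M | 0.297 M | 5.0 mM |  | 40 h |
| larch | 0.99 M | 0.297 M | 15 mM |  | 40 h |
| cedar | 0.99 M | 0.297 M | 40 mM |  | 40 h |
| ash | 0.99 M | 0.297 M | 120 mM |  | 40 h |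

- north (time / h: monomer in chains / %, free monomer / %): 3.00: 1.0, 99.6; 8.00: 2.2, 98.5; 15.0: 2.9, 97.3; 40.0: 2.9, 97.3
- south-east (time / h: monomer in chains / %, free monomer / %): 3.00: 5.6, 94.2; 8.00: 13.5, 86.5; 15.0: 17.9, 83.6; 40.0: 19.1, 80.3
- south-west (time / h: monomer in chains / %, free monomer / %): 3.00: 30.9, 68.1; 8.00: 55.6, 43.7; 15.0: 69.1, 31.1; 40.0: 83.1, 15.1

(scatter of a reading: 0.5 percentage points)

- steps under discussion: free monomer + initiator -> living end + monomer in chains; free monomer + living end -> monomer in chains + living end; living end + transfer agent -> dead chain; 2 living end <-> resting dimer
- "hardly changes" means that all values lie within two and a half points (for a concentration: within two and a half percent of the largest)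

1. amount of monomer in chains at the end, in percent of the free monomer charged for alder, oak, larch, cedar, ash, in this order
2. how the row runs (hardly changes / falls all the way / falls, then rises / rises all the way / rises, then falls)

I kept the balance of the initiator, charged below the transfer agent. One initiator gave one living end. That end, however long it grew or sat as resting dimer, left as one dead chain by taking one transfer agent. So two rates per living end stood against each other: growth, proportional to c(free monomer), and death, proportional to c(transfer agent). Dividing the two balances removed c(living end), whatever it did in time:

ln[c(free monomer, start) / c(free monomer)] = S · ln[c(transfer agent, start) / c(transfer agent)]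

With the end balance below, the south-east reading at 40.0 h gave S = 4.54, an effective ratio of growth to death, a selectivity factor; it came from one scattered reading and carried the free monomer taken up by initiation, which the equation above leaves out. The north run read 4.50. At the charge, an end added about 15.1 monomer before it died.

Once the initiator had turned into ends and these, resting dimer included, had died, the balance gave:

c(transfer agent, end) = c(transfer agent, start) − c(initiator, start)

My estimates of the final monomer in chains, from alder to ash, were therefore 2.27 %, 7.42 %, 21.0 %, 48.2 % and 90.5 %. But south-west read 83.1 % at 40.0 h against an estimate of 92.7 %, so I expected ash to stand below its estimate at 40 h.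

The forecast gave 2.4 %, 7.7 %, 20.3 %, 45 % and 81 %, so its cedar and ash stood below my estimates, with the words “the resting dimer stores living ends”. Its shape was: rises all the way.

The flasks gave 2.30 %, 7.41 %, 20.3 %, 44.8 % and 82.1 %: rises all the way.

    free monomer + initiator → living end + monomer in chains (k = 6.90 × 10⁻⁵ M⁻¹ s⁻¹)
    free monomer + living end → monomer in chains + living end, rate k2*[living end]*[free monomer] (k = 0.00160 M⁻¹ s⁻¹)
    living end + transfer agent → dead chain (kL = 3.70 × 10⁻⁴ M⁻¹ s⁻¹)
    2 living end ⇌ resting dimer (K = 440 M⁻¹, k = 0.00340 M⁻¹ s⁻¹)

What could overturn the forecast shows in the alder run with the transfer step taken away: it ends at 20.5 % monomer in chains against 2.30 %, one part of why alder stays low. With S and the transfer agent left after 400 h, ash reckons to 9.52 % free monomer, and 8.39 % stands in the flask. Cedar, at the same time, reckons to 51.8 % free monomer against 50.9 %.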